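Assumption: the absolute configuration is read from the SMILES as written. Ring labels are mine: ring A = cyclohexane bearing the acrylic acid, ring B = δ-lactone, ring C = cyclohexanone, ring D = bridging oxolane. Nothing here has been run or computed; stereochemical outcomes are predictions from transition-state models.

**Retrosynthetic overview**
1. Target ⇒ open ring D (oxa-Michael retron) and ring B (lactone plus formaldehyde aldol at the spiro carbon) ⇒ enone ester acid 23.
2. 23 ⇒ acetyl compound 21 (acrylic acid from the methyl ketone via enol triflate carbonylation) ⇒ 20 by opening ring A at the bond made by an intramolecular Michael addition.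
3. 20 ⇒ ring C ketal 10 (fragment 1) + (Z)-2-(hydroxymethyl)enoate 17 (fragment 2), joined by a ketal Claisen rearrangement.
4. Fragment 1 ⇒ intramolecular aldol condensation of a keto aldehyde from Evans methallylation of 3,3-dimethylpent-4-enoic acid; fragment 2 ⇒ 5-chloropentan-2-one via an ynoate.
5. Ring order: C (aldol condensation), A (Michael), B (aldol/lactonisation), D (oxa-Michael).

**Fragment 1 (ring C)**

Step 1
Reactants: 1 3,3-dimethylpent-4-enoic acid; 2 (4R)-4-benzyl-1,3-oxazolidin-2-one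
Product: 4 (4R)-4-benzyl-3-(3,3-dimethylpent-4-enoyl)-1,3-oxazolidin-2-one, via mixed pivalic anhydride 3 (not isolated)
Conditions: t-BuCOCl, NEt3, THF, −20 °C; then 2, LiCl, −20 °C → rt
Reagents that add atoms: none
Why: N-acylation of the oxazolidinone through the mixed anhydride (LiCl/NEt3 protocol); no stereocentre is formed.

Step 2
Reactants: 4 (4R)-4-benzyl-3-(3,3-dimethylpent-4-enoyl)-1,3-oxazolidin-2-one
Product: 5 (4R)-4-benzyl-3-[(2R)-3,3-dimethyl-2-(2-methylprop-2-en-1-yl)pent-4-enoyl]-1,3-oxazolidin-2-one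
Conditions: NaN(SiMe3)2, THF, −78 °C; CH2=C(CH3)CH2Br, −78 → −30 °C
Reagents that add atoms: 3-bromo-2-methylprop-1-ene, C=C(C)CBr
Why: Evans asymmetric alkylation; the chelated Z-enolate is alkylated on the face opposite the benzyl group, which sets the (2R) centre (the future ring C carbon bearing CH2O).

Step 3
Reactants: 5 (4R)-4-benzyl-3-[(2R)-3,3-dimethyl-2-(2-methylprop-2-en-1-yl)pent-4-enoyl]-1,3-oxazolidin-2-one
Product: 6 (2R)-3,3-dimethyl-2-(2-methylprop-2-en-1-yl)pent-4-en-1-ol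
Conditions: LiBH4, H2O (1 equiv), Et2O, 0 °C
Reagents that add atoms: none
Why: Reductive removal of the auxiliary (hydride reduction of the imide carbonyl); the α-centre is not enolised and the alkenes are inert.

Step 4
Reactants: 6 (2R)-3,3-dimethyl-2-(2-methylprop-2-en-1-yl)pent-4-en-1-ol
Product: 7 tert-butyl{[(2R)-3,3-dimethyl-2-(2-methylprop-2-en-1-yl)pent-4-en-1-yl]oxy}diphenylsilane
Conditions: t-BuPh2SiCl, imidazole, DMF, rt
Reagents that add atoms: tert-butyl(chloro)diphenylsilane, CC(C)(C)[Si](Cl)(c1ccccc1)c1ccccc1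
Why: Silyl protection of the primary alcohol; this ether survives the later acid, base and heat and is removed by fluoride at the end.

Step 5
Reactants: 7 tert-butyl{[(2R)-3,3-dimethyl-2-(2-methylprop-2-en-1-yl)pent-4-en-1-yl]oxy}diphenylsilane
Product: 9 (5R)-5-{[tert-butyl(diphenyl)silyl]oxymethyl}-4,4-dimethylcyclohex-2-en-1-one, via keto aldehyde 8 (not isolated)
Conditions: O3, CH2Cl2, −78 °C (indicator end point); PPh3, −78 °C → rt; evaporate; KOH, MeOH, 0 °C → rt
Reagents that add atoms: ozone, [O-][O+]=O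
Why: Ozonolysis of both terminal alkenes, then intramolecular aldol condensation of the methyl ketone CH3 onto the non-enolisable neopentyl aldehyde (only the six-membered closure can dehydrate) closes ring C; the stereocentre is β to the ketone and untouched.

Step 6
Reactants: 9 (5R)-5-{[tert-butyl(diphenyl)silyl]oxymethyl}-4,4-dimethylcyclohex-2-en-1-one
Product: 10 tert-butyl{[(1R)-5,5-dimethoxy-2,2-dimethylcyclohex-3-en-1-yl]methoxy}diphenylsilane
Conditions: HC(OMe)3, MeOH, camphorsulfonic acid (cat.), rt; NEt3 quench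
Reagents that add atoms: trimethyl orthoformate, COC(OC)OC
Why: Acid-catalysed ketalisation; the gem-dimethyl group blocks conjugate addition of methanol and there is no γ-hydrogen, so the alkene cannot migrate.

**Fragment 2 (chain)**

Step 7
Reactants: 11 5-chloropentan-2-one
Product: 12 2-(3-chloropropyl)-2-methyl-1,3-dioxolane
Conditions: HOCH2CH2OH, p-TsOH (cat.), toluene, reflux (Dean–Stark)
Reagents that add atoms: ethane-1,2-diol, OCCO
Why: Ketalisation masks the ketone against the acetylide, butyllithium and the enol-ether chemistry that follow.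

Step 8
Reactants: 12 2-(3-chloropropyl)-2-methyl-1,3-dioxolane
Product: 13 2-methyl-2-(pent-4-yn-1-yl)-1,3-dioxolane
Conditions: LiC≡CH·H2NCH2CH2NH2, NaI (cat.), DMSO, rt
Reagents that add atoms: lithium acetylide–ethylenediamine complex, [Li]C#C.NCCN
Why: SN2 alkynylation of the primary halide (iodide catalysis).

Step 9
Reactants: 13 2-methyl-2-(pent-4-yn-1-yl)-1,3-dioxolane
Product: 14 methyl 6-(2-methyl-1,3-dioxolan-2-yl)hex-2-ynoate
Conditions: n-BuLi, THF, −78 °C; ClCO2Me, −78 → 0 °C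
Reagents that add atoms: methyl chloroformate, COC(=O)Cl
Why: Deprotonation of the terminal alkyne and C-acylation of the lithium acetylide.

Step 10
Reactants: 14 methyl 6-(2-methyl-1,3-dioxolan-2-yl)hex-2-ynoate
Product: 15 methyl (2E)-6-(2-methyl-1,3-dioxolan-2-yl)-2-(tributylstannyl)hex-2-enoate
Conditions: Bu3SnH, Pd(PPh3)4 (2 mol %), THF, 0 °C → rt
Reagents that add atoms: tributyltin hydride, CCCC[SnH](CCCC)CCCC
Why: Palladium-catalysed syn-hydrostannation of the ynoate puts tin on the α-carbon and hydrogen on the β-carbon, so the chain ends up cis to the ester.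

Step 11
Reactants: 15 methyl (2E)-6-(2-methyl-1,3-dioxolan-2-yl)-2-(tributylstannyl)hex-2-enoate
Product: 16 methyl (2E)-2-iodo-6-(2-methyl-1,3-dioxolan-2-yl)hex-2-enoate
Conditions: I2, CH2Cl2, 0 °C
Reagents that add atoms: iodine, II
Why: Iododestannylation with retention of alkene geometry.

Step 12
Reactants: 16 methyl (2E)-2-iodo-6-(2-methyl-1,3-dioxolan-2-yl)hex-2-enoate
Product: 17 methyl (2Z)-2-(hydroxymethyl)-6-(2-methyl-1,3-dioxolan-2-yl)hex-2-enoate
Conditions: Bu3SnCH2OH, Pd(PPh3)4 (5 mol %), dioxane, 90 °C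
Reagents that add atoms: (tributylstannyl)methanol, OC[Sn](CCCC)(CCCC)CCCC
Why: Stille coupling (zerovalent palladium, retention of geometry) installs CH2OH trans to the chain, giving the (Z)-enoate needed for the Claisen step.

**Union and completion**

Step 13
Reactants: 10 tert-butyl{[(1R)-5,5-dimethoxy-2,2-dimethylcyclohex-3-en-1-yl]methoxy}diphenylsilane; 17 methyl (2Z)-2-(hydroxymethyl)-6-(2-methyl-1,3-dioxolan-2-yl)hex-2-enoate
Product: 20 methyl (3S)-3-[(1R,6R)-6-{[tert-butyl(diphenyl)silyl]oxymethyl}-5,5-dimethyl-2-oxocyclohex-3-en-1-yl]-2-methylidene-7-oxooctanoate, via allyl dienol ether 18 (not isolated), via dioxolane Claisen product 19 (not isolated)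
Conditions: EtCO2H (cat.), xylene, 135 °C (MeOH distilled off); then 1 M HCl, THF, rt
Reagents that add atoms: water, O
Why: Saucy–Marbet-type ketal Claisen rearrangement; the ring-fixed enol ether reacts through a chair transition state on the face opposite the CH2OSi group with the chain of the (Z)-enoate pseudo-equatorial, which sets the ring A carbon attached to ring C and unveils the α-substituted acrylate, and the acid work-up frees the methyl ketone.

Step 14
Reactants: 20 methyl (3S)-3-[(1R,6R)-6-{[tert-butyl(diphenyl)silyl]oxymethyl}-5,5-dimethyl-2-oxocyclohex-3-en-1-yl]-2-methylidene-7-oxooctanoate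
Product: 21 methyl (1S,2S,5R)-5-acetyl-2-[(1R,6R)-6-{[tert-butyl(diphenyl)silyl]oxymethyl}-5,5-dimethyl-2-oxocyclohex-3-en-1-yl]cyclohexane-1-carboxylate
Conditions: KOtBu (0.3 equiv), t-BuOH/THF, 0 °C; AcOH quench
Reagents that add atoms: none
Why: Intramolecular Michael addition (6-endo-trig) of the internal methyl ketone enolate onto the acrylate CH2 closes ring A; the ester enolate is protonated anti to the bulky ring C substituent (cis ester, kinetic) and the enolisable acetyl centre settles equatorial, trans to that substituent.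

Step 15
Reactants: 21 methyl (1S,2S,5R)-5-acetyl-2-[(1R,6R)-6-{[tert-butyl(diphenyl)silyl]oxymethyl}-5,5-dimethyl-2-oxocyclohex-3-en-1-yl]cyclohexane-1-carboxylate
Product: 22 methyl (1S,2S,5R)-2-[(1R,6R)-6-{[tert-butyl(diphenyl)silyl]oxymethyl}-5,5-dimethyl-2-oxocyclohex-3-en-1-yl]-5-{1-[(trifluoromethanesulfonyl)oxy]ethenyl}cyclohexane-1-carboxylate
Conditions: KN(SiMe3)2 (1.05 equiv), THF, −78 °C; PhNTf2
Reagents that add atoms: N-phenylbis(trifluoromethanesulfonimide), O=S(=O)(N(c1ccccc1)S(=O)(=O)C(F)(F)F)C(F)(F)F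
Why: Kinetic deprotonation of the unhindered acetyl CH3 and O-triflation give the terminal enol triflate; the only α-hydrogen of the ring C ketone is flanked by two tertiary carbons and the ester α-hydrogen is far less acidic.

Step 16
Reactants: 22 methyl (1S,2S,5R)-2-[(1R,6R)-6-{[tert-butyl(diphenyl)silyl]oxymethyl}-5,5-dimethyl-2-oxocyclohex-3-en-1-yl]-5-{1-[(trifluoromethanesulfonyl)oxy]ethenyl}cyclohexane-1-carboxylate
Product: 23 2-[(1R,3S,4S)-4-[(1R,6R)-6-{[tert-butyl(diphenyl)silyl]oxymethyl}-5,5-dimethyl-2-oxocyclohex-3-en-1-yl]-3-(methoxycarbonyl)cyclohexyl]prop-2-enoic acid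
Conditions: Pd(OAc)2 (5 mol %), 1,1'-bis(diphenylphosphino)ferrocene, CO (1 atm), NEt3, DMF/H2O, 60 °C; dilute HCl work-up
Reagents that add atoms: carbon monoxide, [C-]#[O+]; water, O
Why: Palladium-catalysed hydroxycarbonylation (oxidative addition of the vinyl triflate to zerovalent palladium, CO insertion, hydrolysis of the acyl complex) gives the α-substituted acrylic acid without touching enone, ester or silyl ether.

Step 17
Reactants: 23 2-[(1R,3S,4S)-4-[(1R,6R)-6-{[tert-butyl(diphenyl)silyl]oxymethyl}-5,5-dimethyl-2-oxocyclohex-3-en-1-yl]-3-(methoxycarbonyl)cyclohexyl]prop-2-enoic acid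
Product: 25 2-[(1S,4a'R,6S,7'R,8a'S)-6-{[tert-butyl(diphenyl)silyl]oxymethyl}-5,5-dimethyl-1',2-dioxo-octahydrospiro[cyclohex-3-ene-1,4'-isochromen]-7'-yl]prop-2-enoic acid, via hydroxymethyl ketone 24 (not isolated)
Conditions: LiN(iPr)2 (2.2 equiv), THF, −78 → −40 °C; CH2O (gas from cracked paraformaldehyde), −78 °C → rt; aq. HCl work-up
Reagents that add atoms: formaldehyde, C=O
Why: Aldol reaction of the carboxylate/cross-conjugated dienolate dianion with formaldehyde, anti to the neighbouring CH2OSi group, creates the quaternary spiro centre; the lithium alkoxide then closes the δ-lactone (ring B) on the cis methyl ester, which also blocks retro-aldol.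

Step 18
Reactants: 25 2-[(1S,4a'R,6S,7'R,8a'S)-6-{[tert-butyl(diphenyl)silyl]oxymethyl}-5,5-dimethyl-1',2-dioxo-octahydrospiro[cyclohex-3-ene-1,4'-isochromen]-7'-yl]prop-2-enoic acid
Product: 27 CNP0268721.1 2-[(1S,2S,4a'R,5S,7'R,8a'S)-8,8-dimethyl-1',3-dioxo-octahydrospiro[6-oxabicyclo[3.2.1]octane-2,4'-isochromen]-7'-yl]prop-2-enoic acid, via free hydroxy enone 26 (not isolated)
Conditions: Bu4NF (3 equiv), THF, 0 °C → rt; aq. NH4Cl, then pH 3
Reagents that add atoms: none
Why: Fluoride desilylation releases the primary alkoxide, which adds 5-exo to the enone β-carbon (intramolecular oxa-Michael) to close ring D; the new C–O centre is fixed by the bridge geometry.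

**Compound list**
1 | 3,3-dimethylpent-4-enoic acid | C=CC(C)(C)CC(=O)O | starting material
2 | (4R)-4-benzyl-1,3-oxazolidin-2-one | O=C1OC[C@@H](Cc2ccccc2)N1 | starting material
3 | 3,3-dimethylpent-4-enoic pivalic anhydride | C=CC(C)(C)CC(=O)OC(=O)C(C)(C)C | intermediate
4 | (4R)-4-benzyl-3-(3,3-dimethylpent-4-enoyl)-1,3-oxazolidin-2-one | C=CC(C)(C)CC(=O)N1[C@H](Cc2ccccc2)COC1=O | intermediate
5 | (4R)-4-benzyl-3-[(2R)-3,3-dimethyl-2-(2-methylprop-2-en-1-yl)pent-4-enoyl]-1,3-oxazolidin-2-one | C=CC(C)(C)[C@@H](CC(C)=C)C(=O)N1[C@H](Cc2ccccc2)COC1=O | intermediate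
6 | (2R)-3,3-dimethyl-2-(2-methylprop-2-en-1-yl)pent-4-en-1-ol | C=CC(C)(C)[C@@H](CC(C)=C)CO | intermediate
7 | tert-butyl{[(2R)-3,3-dimethyl-2-(2-methylprop-2-en-1-yl)pent-4-en-1-yl]oxy}diphenylsilane | C=CC(C)(C)[C@@H](CC(C)=C)CO[Si](c1ccccc1)(c1ccccc1)C(C)(C)C | intermediate
8 | (3R)-3-{[tert-butyl(diphenyl)silyl]oxymethyl}-2,2-dimethyl-5-oxohexanal | O=CC(C)(C)[C@@H](CC(C)=O)CO[Si](c1ccccc1)(c1ccccc1)C(C)(C)C | intermediate
9 | (5R)-5-{[tert-butyl(diphenyl)silyl]oxymethyl}-4,4-dimethylcyclohex-2-en-1-one | O=C1C=CC(C)(C)[C@H](CO[Si](c2ccccc2)(c2ccccc2)C(C)(C)C)C1 | intermediate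
10 | tert-butyl{[(1R)-5,5-dimethoxy-2,2-dimethylcyclohex-3-en-1-yl]methoxy}diphenylsilane | COC1(OC)C=CC(C)(C)[C@H](CO[Si](c2ccccc2)(c2ccccc2)C(C)(C)C)C1 | intermediate
11 | 5-chloropentan-2-one | CC(=O)CCCCl | starting material
12 | 2-(3-chloropropyl)-2-methyl-1,3-dioxolane | CC1(CCCCl)OCCO1 | intermediate
13 | 2-methyl-2-(pent-4-yn-1-yl)-1,3-dioxolane | CC1(CCCC#C)OCCO1 | intermediate
14 | methyl 6-(2-methyl-1,3-dioxolan-2-yl)hex-2-ynoate | COC(=O)C#CCCCC1(C)OCCO1 | intermediate
15 | methyl (2E)-6-(2-methyl-1,3-dioxolan-2-yl)-2-(tributylstannyl)hex-2-enoate | COC(=O)/C(=C\CCCC1(C)OCCO1)[Sn](CCCC)(CCCC)CCCC | intermediate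
16 | methyl (2E)-2-iodo-6-(2-methyl-1,3-dioxolan-2-yl)hex-2-enoate | COC(=O)/C(I)=C\CCCC1(C)OCCO1 | intermediate
17 | methyl (2Z)-2-(hydroxymethyl)-6-(2-methyl-1,3-dioxolan-2-yl)hex-2-enoate | COC(=O)/C(CO)=C\CCCC1(C)OCCO1 | intermediate
18 | methyl (2Z)-2-{[((3R)-3-{[tert-butyl(diphenyl)silyl]oxymethyl}-4,4-dimethylcyclohexa-1,5-dien-1-yl)oxy]methyl}-6-(2-methyl-1,3-dioxolan-2-yl)hex-2-enoate | COC(=O)/C(COC1=C[C@@H](CO[Si](c2ccccc2)(c2ccccc2)C(C)(C)C)C(C)(C)C=C1)=C\CCCC1(C)OCCO1 | intermediate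
19 | methyl (3S)-3-[(1R,6R)-6-{[tert-butyl(diphenyl)silyl]oxymethyl}-5,5-dimethyl-2-oxocyclohex-3-en-1-yl]-2-methylidene-6-(2-methyl-1,3-dioxolan-2-yl)hexanoate | O=C1C=CC(C)(C)[C@H](CO[Si](c2ccccc2)(c2ccccc2)C(C)(C)C)[C@H]1[C@H](CCCC1(C)OCCO1)C(=C)C(=O)OC | intermediate
20 | methyl (3S)-3-[(1R,6R)-6-{[tert-butyl(diphenyl)silyl]oxymethyl}-5,5-dimethyl-2-oxocyclohex-3-en-1-yl]-2-methylidene-7-oxooctanoate | O=C1C=CC(C)(C)[C@H](CO[Si](c2ccccc2)(c2ccccc2)C(C)(C)C)[C@H]1[C@H](CCCC(C)=O)C(=C)C(=O)OC | intermediate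
21 | methyl (1S,2S,5R)-5-acetyl-2-[(1R,6R)-6-{[tert-butyl(diphenyl)silyl]oxymethyl}-5,5-dimethyl-2-oxocyclohex-3-en-1-yl]cyclohexane-1-carboxylate | O=C1C=CC(C)(C)[C@H](CO[Si](c2ccccc2)(c2ccccc2)C(C)(C)C)[C@H]1[C@@H]1CC[C@@H](C(C)=O)C[C@@H]1C(=O)OC | intermediate
22 | methyl (1S,2S,5R)-2-[(1R,6R)-6-{[tert-butyl(diphenyl)silyl]oxymethyl}-5,5-dimethyl-2-oxocyclohex-3-en-1-yl]-5-{1-[(trifluoromethanesulfonyl)oxy]ethenyl}cyclohexane-1-carboxylate | O=C1C=CC(C)(C)[C@H](CO[Si](c2ccccc2)(c2ccccc2)C(C)(C)C)[C@H]1[C@@H]1CC[C@@H](C(=C)OS(=O)(=O)C(F)(F)F)C[C@@H]1C(=O)OC | intermediate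
23 | 2-[(1R,3S,4S)-4-[(1R,6R)-6-{[tert-butyl(diphenyl)silyl]oxymethyl}-5,5-dimethyl-2-oxocyclohex-3-en-1-yl]-3-(methoxycarbonyl)cyclohexyl]prop-2-enoic acid | O=C1C=CC(C)(C)[C@H](CO[Si](c2ccccc2)(c2ccccc2)C(C)(C)C)[C@H]1[C@@H]1CC[C@@H](C(=C)C(=O)O)C[C@@H]1C(=O)OC | intermediate
24 | 2-[(1R,3S,4R)-4-[(1S,6S)-6-{[tert-butyl(diphenyl)silyl]oxymethyl}-1-(hydroxymethyl)-5,5-dimethyl-2-oxocyclohex-3-en-1-yl]-3-(methoxycarbonyl)cyclohexyl]prop-2-enoic acid | C=C(C(=O)O)[C@@H]1CC[C@@H]([C@]2(CO)C(=O)C=CC(C)(C)[C@@H]2CO[Si](c2ccccc2)(c2ccccc2)C(C)(C)C)[C@H](C1)C(=O)OC | intermediate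
25 | 2-[(1S,4a'R,6S,7'R,8a'S)-6-{[tert-butyl(diphenyl)silyl]oxymethyl}-5,5-dimethyl-1',2-dioxo-octahydrospiro[cyclohex-3-ene-1,4'-isochromen]-7'-yl]prop-2-enoic acid | C=C(C(=O)O)[C@@H]1CC[C@@H]2[C@H](C1)C(=O)OC[C@]21C(=O)C=CC(C)(C)[C@@H]1CO[Si](c1ccccc1)(c1ccccc1)C(C)(C)C | intermediate
26 | 2-[(1S,4a'R,6S,7'R,8a'S)-6-(hydroxymethyl)-5,5-dimethyl-1',2-dioxo-octahydrospiro[cyclohex-3-ene-1,4'-isochromen]-7'-yl]prop-2-enoic acid | C=C(C(=O)O)[C@@H]1CC[C@@H]2[C@H](C1)C(=O)OC[C@]21C(=O)C=CC(C)(C)[C@@H]1CO | intermediate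
27 | CNP0268721.1, 2-[(1S,2S,4a'R,5S,7'R,8a'S)-8,8-dimethyl-1',3-dioxo-octahydrospiro[6-oxabicyclo[3.2.1]octane-2,4'-isochromen]-7'-yl]prop-2-enoic acid | C=C(C(=O)O)[C@@H]1CC[C@@H]2[C@H](C1)C(=O)OC[C@]21C(=O)C[C@@H]2OC[C@H]1C2(C)C | target

**Step count**
Total: 18 steps. Longest linear sequence: 12 steps (steps 1–6 then 13–18; the chain branch, steps 7–12 then 13–18, is equally long).

**Three steps most likely to fail**

Step 13 (ketal Claisen union). The exchange of a hindered, electron-poor allylic alcohol onto the enone ketal at 135 °C under acid may be slow or erode material, and the facial/chair preference may leak. The fallback replaces the sigmatropic union by an enolate SN2' alkylation and sets out from 9 and 17. Alcohol 17 is converted with CBr4/PPh3 (CH2Cl2, 0 °C) into methyl (2E)-2-(bromomethyl)-6-(2-methyl-1,3-dioxolan-2-yl)hex-2-enoate F1. The lithium dienolate of enone 9 (LiN(iPr)2, THF, −78 °C) is then added to F1; conjugate addition at the alkene carbon carrying the chain followed by loss of bromide gives 19 directly. The fallback comes back to the route at 19, which the HCl treatment of step 13 converts into 20. Stereocontrol at the new centre would then rest on a chelated closed transition state and may require separation of epimers.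

Step 14 (ring A Michael closure). Under alkoxide the ketone enolate could instead acylate the ester (Claisen-type six-ring closure), sit in reversible aldol traps with the ring C ketone, or epimerise the new ester centre.

Step 17 (hydroxymethylation and lactonisation). The α-hydrogen of the ring C ketone is very hindered, the ester α-hydrogen may compete with amide base, and the aldolate can revert before lactonising. The fallback uses soft enolisation and a Lewis-acid aldol in water and sets out from 23. Me3SiOTf/NEt3 (CH2Cl2, 0 °C) gives trimethylsilyl 2-[(1R,3S,4R)-4-[(6S)-6-{[tert-butyl(diphenyl)silyl]oxymethyl}-5,5-dimethyl-2-[(trimethylsilyl)oxy]cyclohexa-1,3-dien-1-yl]-3-(methoxycarbonyl)cyclohexyl]prop-2-enoate F2. Sc(OTf)3-catalysed Mukaiyama aldol with aqueous formaldehyde in THF, again anti to the CH2OSi group, gives 24 with hydrolysis of the silyl ester. Camphorsulfonic acid (cat.) in toluene at 60 °C then closes the lactone, and the fallback comes back at 25.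

**Further compounds**
F1 | step 13 | methyl (2E)-2-(bromomethyl)-6-(2-methyl-1,3-dioxolan-2-yl)hex-2-enoate | COC(=O)/C(CBr)=C\CCCC1(C)OCCO1
F2 | step 17 | trimethylsilyl 2-[(1R,3S,4R)-4-[(6S)-6-{[tert-butyl(diphenyl)silyl]oxymethyl}-5,5-dimethyl-2-[(trimethylsilyl)oxy]cyclohexa-1,3-dien-1-yl]-3-(methoxycarbonyl)cyclohexyl]prop-2-enoate | C=C(C(=O)O[Si](C)(C)C)[C@@H]1CC[C@@H](C2=C(O[Si](C)(C)C)C=CC(C)(C)[C@@H]2CO[Si](c2ccccc2)(c2ccccc2)C(C)(C)C)[C@H](C1)C(=O)OC
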